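**Retrosynthetic overview**

1. In ring A (C1 ethyl, C2 methyl, C3 aryl, C4 methyl, C5 aryl, C6 spiro), C3 is an ArCH carbon sitting between the two methyl-bearing carbons C2 and C4. Removing it leaves a spiro[4.5] cyclopentanone (C6–C1–C2(=O)–C4–C5), so C2–C3 and C3–C4 are both made by inserting an aryl-carbene carbon into the C2–C4 bond of that ketone.
2. The C2 ketone that remains after insertion is the handle for the axial C2 methyl (methylenation, then hydrogenation from the equatorial face).
3. The spiro cyclopentanone comes from an α-diazoketone by ipso attack of one of two identical aryl groups on C5 (C1–C6 bond); this one step creates the five-membered ring and the dienone ring and sets C5, C6 and C1.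
4. The diazoketone comes from a propyl ketone, made from an aldehyde whose C4 stereocentre is set by enamine-catalysed alkylation of propanal with the bis-aryl carbinol (C4–C5 bond).
5. Ring order: the five-membered ring and the dienone ring form together (step 6); the five-membered ring is then enlarged to ring A (step 8).

Key step: step 8

Remark: atoms carry the target labels throughout (ring A C1–C6 with C6 spiro; dienone ring C7–C11 with C9 the carbonyl and C8, C11 the methoxy carbons), aryl means 2,4,5-trimethoxyphenyl, and the sense of induction in step 2 is assigned from the benzyl-shielding model of the imidazolidinone enamine.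

**Route**

Step 1
Reactants: 1 1-bromo-2,4,5-trimethoxybenzene; 2 2,4,5-trimethoxybenzaldehyde
Product: 4 bis(2,4,5-trimethoxyphenyl)methanol, via 2,4,5-trimethoxyphenyllithium 3 (not isolated)
Conditions: n-BuLi, THF, −78 °C; then 2, −78 → 0 °C; water quench
Reagents that add atoms: none
Why: Bromine–lithium exchange followed by 1,2-addition of the aryllithium to the aldehyde should give the carbinol, which has two identical aryl groups and therefore no stereocentre.

Step 2
Reactants: 4 bis(2,4,5-trimethoxyphenyl)methanol; 5 propanal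
Product: 6 (2S)-2-methyl-3,3-bis(2,4,5-trimethoxyphenyl)propanal
Conditions: (2R,5R)-5-benzyl-2-tert-butyl-3-methylimidazolidin-4-one·CF3CO2H (20 mol %), 5 (3 equiv), Et2O, 0 °C
Reagents that add atoms: none
Why: In this enamine-catalysed SN1-type α-alkylation of an aldehyde the carbinol should ionise to a benzhydryl cation stabilised by ortho- and para-methoxy groups, and the E-enamine of propanal should capture it on the face opposite the catalyst benzyl group, setting C4 as S.

Step 3
Reactants: 6 (2S)-2-methyl-3,3-bis(2,4,5-trimethoxyphenyl)propanal; 7 propylmagnesium chloride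
Product: 8 (2S)-2-methyl-1,1-bis(2,4,5-trimethoxyphenyl)hexan-3-ol (both C3 epimers)
Conditions: THF, −78 → 0 °C; aq NH4Cl
Reagents that add atoms: none
Why: Grignard addition to the aldehyde at low temperature should outrun enolisation, so C4 is kept, and the new carbinol centre is erased in step 4.

Step 4
Reactants: 8 (2S)-2-methyl-1,1-bis(2,4,5-trimethoxyphenyl)hexan-3-ol
Product: 9 (2S)-2-methyl-1,1-bis(2,4,5-trimethoxyphenyl)hexan-3-one
Conditions: Dess–Martin periodinane, CH2Cl2, 0 °C → rt
Reagents that add atoms: none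
Why: Dess–Martin oxidation is fast and close to neutral, so the α-stereocentre C4 should not epimerise and the electron-rich rings should be untouched.

Step 5
Reactants: 9 (2S)-2-methyl-1,1-bis(2,4,5-trimethoxyphenyl)hexan-3-one
Product: 11 (2S)-4-diazo-2-methyl-1,1-bis(2,4,5-trimethoxyphenyl)hexan-3-one, via trifluoroacetyl diketone 10 (not isolated)
Conditions: LiN(SiMe3)2, THF, −78 °C; CF3CO2CH2CF3; dilute HCl quench; then CH3SO2N3, Et3N, H2O, MeCN, rt
Reagents that add atoms: methanesulfonyl azide, CS(=O)(=O)N=[N+]=[N-]; 2,2,2-trifluoroethyl trifluoroacetate, O=C(OCC(F)(F)F)C(F)(F)F (atoms only in 10)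
Why: In this deacylative Regitz-type diazo transfer the amide base should deprotonate the unbranched C1 methylene kinetically and not the C4 methine, and the trifluoroacetylated diketone should then accept the diazo group at C1 with loss of the trifluoroacetyl group, leaving C4 untouched.

Step 6
Reactants: 11 (2S)-4-diazo-2-methyl-1,1-bis(2,4,5-trimethoxyphenyl)hexan-3-one
Product: 12 (1S,3S,4R,5S)-1-ethyl-6,9-dimethoxy-3-methyl-4-(2,4,5-trimethoxyphenyl)spiro[4.5]deca-6,9-diene-2,8-dione (target labels: C1 S, C4 S, C5 R, C6 S)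
Conditions: CF3CO2H, CH2Cl2, −20 °C; cold aq NaHCO3
Reagents that add atoms: none
Why: In this acid-promoted dearomatising spirocyclisation of an α-diazoketone (Ar1-5 participation) the C1 diazonium ion should be displaced by the ipso carbon of one aryl ring and the arenium ion should lose its para O-methyl group to trifluoroacetate, with the spectator aryl on C5 trans to the C4 methyl, the methoxy-bearing C11 on the side of C5–H, and the epimerisable C1 ethyl on the face of the C7–H arm.

Step 7
Reactants: 2 2,4,5-trimethoxybenzaldehyde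
Product: 13 (E)-(2,4,5-trimethoxybenzylidene)hydrazine
Conditions: N2H4·H2O (excess), EtOH, rt
Reagents that add atoms: hydrazine, NN
Why: Condensation of the aldehyde with excess hydrazine should give the free hydrazone, the excess suppressing azine formation.

Step 8
Reactants: 12 spiro[4.5]decadienedione (C2 ketone); 13 (E)-(2,4,5-trimethoxybenzylidene)hydrazine
Product: 15 (1S,3S,4S,5R,6S)-1-ethyl-8,11-dimethoxy-4-methyl-3,5-bis(2,4,5-trimethoxyphenyl)spiro[5.5]undeca-7,10-diene-2,9-dione, via 1-(diazomethyl)-2,4,5-trimethoxybenzene 14 (not isolated)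
Conditions: 13, MnO2, CH2Cl2, 0 °C, cold filtration; filtrate added slowly to 12, Sc(OTf)3 (20 mol %), toluene, −78 → −40 °C; then DBU (cat.), rt
Reagents that add atoms: none
Why: Sc(OTf)3 should activate the strained, non-conjugated C2 carbonyl so that the nucleophilic diazo carbon of 14 adds to it (C2–C3 bond), and in the resulting β-oxido diazonium betaine C4 should shift from C2 to C3 as N2 leaves (C3–C4 bond), with retention at C4 and return of the C2 carbonyl. The closest known reaction is the Sc(OTf)3-catalysed homologation of cycloalkanones with aryldiazomethanes, a Tiffeneau–Demjanov-type (Büchner–Curtius–Schlotterbeck) ring enlargement. No ring is closed by cyclisation; the five-membered ring is enlarged to six-membered ring A by a 1,2-shift that inserts one carbon. The new stereocentre C3 is benzylic and α to the ketone, so it is set under thermodynamic control (DBU) with the aryl equatorial and trans to the C4 methyl, in the chair that also holds the C1 ethyl, C4 methyl and C5 aryl equatorial; a C1 epimer carried from step 6 would converge in the same equilibration. The step needs chemoselectivity for C2 over the vinylogous-ester carbonyl C9, which the much lower electrophilicity of C9 should secure, and migration of C4 in preference to C1, which is expected because C1 is neopentyl (next to quaternary C6) and bears the larger ethyl group, so the betaine rotamer with C4 antiperiplanar to N2 is the less hindered one.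

Step 9
Reactants: 15 ring A 2-ketone
Product: 16 (1R,3R,4R,5R,6S)-1-ethyl-8,11-dimethoxy-4-methyl-2-methylidene-3,5-bis(2,4,5-trimethoxyphenyl)spiro[5.5]undeca-7,10-dien-9-one
Conditions: Zn, CH2Br2, TiCl4, THF, 0 °C (reagent preformed); then 15, CH2Cl2, 0 °C → rt
Reagents that add atoms: dibromomethane, BrCBr
Why: The Takai–Lombardo methylenation reagent is non-basic, so the epimerisable C1 and C3 centres should be kept, and it should attack the saturated C2 ketone in preference to the cross-conjugated vinylogous-ester carbonyl C9.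

Step 10
Reactants: 16 2-methylidene compound
Product: 17 tatanan B, (1R,2S,3S,4R,5R,6S)-1-ethyl-8,11-dimethoxy-2,4-dimethyl-3,5-bis(2,4,5-trimethoxyphenyl)spiro[5.5]undeca-7,10-dien-9-one
Conditions: H2 (1–4 atm), RhCl(PPh3)3 (20 mol %), benzene/EtOH, rt
Reagents that add atoms: none
Why: Homogeneous hydrogenation with RhCl(PPh3)3 should reduce only the 1,1-disubstituted exocyclic alkene, and because the axial face of C2 is blocked by the axial C7 arm on C6, hydrogen should arrive from the equatorial side and leave the new C2 methyl axial (S).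

**Compound list**

1 | 1-bromo-2,4,5-trimethoxybenzene | COc1cc(OC)c(Br)cc1OC | starting material
2 | 2,4,5-trimethoxybenzaldehyde | COc1cc(OC)c(C=O)cc1OC | starting material
3 | 2,4,5-trimethoxyphenyllithium | [Li]c1cc(OC)c(OC)cc1OC | intermediate (not isolated)
4 | bis(2,4,5-trimethoxyphenyl)methanol | OC(c1cc(OC)c(OC)cc1OC)c1cc(OC)c(OC)cc1OC | intermediate
5 | propanal | CCC=O | starting material
6 | (2S)-2-methyl-3,3-bis(2,4,5-trimethoxyphenyl)propanal | O=C[C@@H](C)C(c1cc(OC)c(OC)cc1OC)c1cc(OC)c(OC)cc1OC | intermediate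
7 | propylmagnesium chloride (commercial solution) | CCC[Mg]Cl | starting material
8 | (2S)-2-methyl-1,1-bis(2,4,5-trimethoxyphenyl)hexan-3-ol, both C3 epimers | CCCC(O)[C@@H](C)C(c1cc(OC)c(OC)cc1OC)c1cc(OC)c(OC)cc1OC | intermediate
9 | (2S)-2-methyl-1,1-bis(2,4,5-trimethoxyphenyl)hexan-3-one | CCCC(=O)[C@@H](C)C(c1cc(OC)c(OC)cc1OC)c1cc(OC)c(OC)cc1OC | intermediate
10 | (5S)-3-ethyl-1,1,1-trifluoro-5-methyl-6,6-bis(2,4,5-trimethoxyphenyl)hexane-2,4-dione | CCC(C(=O)C(F)(F)F)C(=O)[C@@H](C)C(c1cc(OC)c(OC)cc1OC)c1cc(OC)c(OC)cc1OC | intermediate (not isolated)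
11 | (2S)-4-diazo-2-methyl-1,1-bis(2,4,5-trimethoxyphenyl)hexan-3-one | CCC(=[N+]=[N-])C(=O)[C@@H](C)C(c1cc(OC)c(OC)cc1OC)c1cc(OC)c(OC)cc1OC | intermediate
12 | (1S,3S,4R,5S)-1-ethyl-6,9-dimethoxy-3-methyl-4-(2,4,5-trimethoxyphenyl)spiro[4.5]deca-6,9-diene-2,8-dione; ethyl and aryl cis, methyl trans to aryl | CC[C@@H]1C(=O)[C@@H](C)[C@H](c2cc(OC)c(OC)cc2OC)[C@]12C=C(OC)C(=O)C=C2OC | intermediate
13 | (E)-(2,4,5-trimethoxybenzylidene)hydrazine | N/N=C/c1cc(OC)c(OC)cc1OC | intermediate
14 | 1-(diazomethyl)-2,4,5-trimethoxybenzene | [N-]=[N+]=Cc1cc(OC)c(OC)cc1OC | intermediate (not isolated)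
15 | (1S,3S,4S,5R,6S)-1-ethyl-8,11-dimethoxy-4-methyl-3,5-bis(2,4,5-trimethoxyphenyl)spiro[5.5]undeca-7,10-diene-2,9-dione | CC[C@@H]1C(=O)[C@H](c2cc(OC)c(OC)cc2OC)[C@@H](C)[C@H](c2cc(OC)c(OC)cc2OC)[C@]12C=C(OC)C(=O)C=C2OC | intermediate
16 | (1R,3R,4R,5R,6S)-1-ethyl-8,11-dimethoxy-4-methyl-2-methylidene-3,5-bis(2,4,5-trimethoxyphenyl)spiro[5.5]undeca-7,10-dien-9-one | CC[C@@H]1C(=C)[C@H](c2cc(OC)c(OC)cc2OC)[C@@H](C)[C@H](c2cc(OC)c(OC)cc2OC)[C@]12C=C(OC)C(=O)C=C2OC | intermediate
17 | tatanan B, (1R,2S,3S,4R,5R,6S)-1-ethyl-8,11-dimethoxy-2,4-dimethyl-3,5-bis(2,4,5-trimethoxyphenyl)spiro[5.5]undeca-7,10-dien-9-one | CC[C@@H]1[C@H](C)[C@H](c2cc(OC)c(OC)cc2OC)[C@@H](C)[C@H](c2cc(OC)c(OC)cc2OC)[C@]12C=C(OC)C(=O)C=C2OC | target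

**Step count**

Total steps: 10. Longest linear sequence: 9 (steps 1–6, then 8–10); step 7 is a one-step side branch.

**Steps most likely to fail**

1. Step 8 (key step). The electron-rich diazo compound may be consumed on Sc(OTf)3 (azine or stilbene formation) faster than it adds to the doubly flanked C2 carbonyl, or C1 may migrate in place of C4. The fallback is a stepwise semipinacol homologation that separates the addition from the shift; it sets out from 12 and 2 and comes back at 15. Aldehyde 2 and benzeneselenol (ZnCl2, CH2Cl2) should give the selenoacetal bis(phenylselanyl)(2,4,5-trimethoxyphenyl)methane F1. Selenium–lithium exchange with n-BuLi in THF at −78 °C should give lithio(phenylselanyl)(2,4,5-trimethoxyphenyl)methane F2, a strongly nucleophilic and weakly basic carbanion, which should add to the C2 carbonyl of 12 to give the β-hydroxy selenide F3. AgBF4 on Al2O3 in CH2Cl2 should then ionise the benzylic C–Se bond and trigger the 1,2-shift of C4, giving 15 after DBU equilibration.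

2. Step 6. Loss of N2 from the secondary α-keto diazonium ion may occur with a 1,2-hydride shift from the ethyl group (enone formation) in competition with ipso attack. The fallback closes the spiro ring from a diazomethyl ketone and adds the ethyl group afterwards; it sets out from 6 and comes back at 12. MeMgBr should add to 6 to give (3S)-3-methyl-4,4-bis(2,4,5-trimethoxyphenyl)butan-2-ol F4, and Dess–Martin oxidation should give (3S)-3-methyl-4,4-bis(2,4,5-trimethoxyphenyl)butan-2-one F5. Trifluoroacetylation (LiN(SiMe3)2, CF3CO2CH2CF3) should give (5S)-1,1,1-trifluoro-5-methyl-6,6-bis(2,4,5-trimethoxyphenyl)hexane-2,4-dione F6, used without isolation, and diazo transfer (CH3SO2N3, Et3N) should give (3S)-1-diazo-3-methyl-4,4-bis(2,4,5-trimethoxyphenyl)butan-2-one F7. CF3CO2H should then cyclise F7 through a primary diazonium ion, which has no hydrogen able to shift, to the 1-unsubstituted spiroketone F8. Kinetic deprotonation at the C1 methylene (LiN(SiMe3)2, THF, −78 °C) and alkylation with iodoethane (DMPU), on the face of the C7–H arm, should return 12.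

3. Step 9. The gem-dimetallic reagent may fail to reach the C2 carbonyl, which is flanked by the C1 ethyl and C3 aryl carbons, or may react at the C9 carbonyl. The fallback is a two-stage Peterson olefination; it sets out from 15 and comes back at 16. Me3SiCH2Li with CeCl3 in THF at −78 °C, a small and weakly basic nucleophile, should add to C2 to give the β-hydroxysilane F9, and KH in THF should then eliminate trimethylsilanolate to give 16.

Further compounds
F1 | step 8 | bis(phenylselanyl)(2,4,5-trimethoxyphenyl)methane | COc1cc(OC)c(C([Se]c2ccccc2)[Se]c2ccccc2)cc1OC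
F2 | step 8 | lithio(phenylselanyl)(2,4,5-trimethoxyphenyl)methane | [Li]C([Se]c1ccccc1)c1cc(OC)c(OC)cc1OC
F3 | step 8 | β-hydroxy selenide from addition at C2 of 12 (mixture at C2 and the selenide carbon) | CC[C@@H]1C(O)(C([Se]c3ccccc3)c3cc(OC)c(OC)cc3OC)[C@@H](C)[C@H](c2cc(OC)c(OC)cc2OC)[C@]12C=C(OC)C(=O)C=C2OC
F4 | step 6 | (3S)-3-methyl-4,4-bis(2,4,5-trimethoxyphenyl)butan-2-ol | CC(O)[C@@H](C)C(c1cc(OC)c(OC)cc1OC)c1cc(OC)c(OC)cc1OC
F5 | step 6 | (3S)-3-methyl-4,4-bis(2,4,5-trimethoxyphenyl)butan-2-one | CC(=O)[C@@H](C)C(c1cc(OC)c(OC)cc1OC)c1cc(OC)c(OC)cc1OC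
F6 | step 6 | (5S)-1,1,1-trifluoro-5-methyl-6,6-bis(2,4,5-trimethoxyphenyl)hexane-2,4-dione | O=C(CC(=O)[C@@H](C)C(c1cc(OC)c(OC)cc1OC)c1cc(OC)c(OC)cc1OC)C(F)(F)F
F7 | step 6 | (3S)-1-diazo-3-methyl-4,4-bis(2,4,5-trimethoxyphenyl)butan-2-one | [N-]=[N+]=CC(=O)[C@@H](C)C(c1cc(OC)c(OC)cc1OC)c1cc(OC)c(OC)cc1OC
F8 | step 6 | 1-unsubstituted spiroketone, 6,9-dimethoxy-3-methyl-4-(2,4,5-trimethoxyphenyl)spiro[4.5]deca-6,9-diene-2,8-dione | C1C(=O)[C@@H](C)[C@H](c2cc(OC)c(OC)cc2OC)[C@]12C=C(OC)C(=O)C=C2OC
F9 | step 9 | β-hydroxysilane from addition of the trimethylsilylmethyl group at C2 of 15 | CC[C@@H]1C(O)(C[Si](C)(C)C)[C@H](c2cc(OC)c(OC)cc2OC)[C@@H](C)[C@H](c2cc(OC)c(OC)cc2OC)[C@]12C=C(OC)C(=O)C=C2OC
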